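**Plan**

1. Retrosynthesis: after removal of four benzyl ethers, the flavanone is cut at C2–C3 and C4–C4a in one stroke. This is a formal [4+2] cycloaddition of an O-aryl oxocarbenium ion (C4a=C8a–O1(+)=C2) with ethoxyethyne, a ketene equivalent that supplies C3–C4. The cation comes from a mixed O-aryl O-pivaloyl acetal, hence from an aldehyde and 3,5-bis(benzyloxy)phenol, and the aldehyde is cut at the aryl–O bond to O3 of the flavonol (SNAr).
2. Forward: kaempferol is benzylated at O7 and O4' (three steps), its 3-OH is arylated with 4-fluorobenzaldehyde, the aldehyde is turned into the acylal, ring C of the flavanone is closed last, and hydrogenolysis ends the route.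
3. Enabling feature: ring A of the flavanone is a phloroglucinol ring, so C4a is ortho to O1 and ortho/para to O5 and O7. The aryl group on O1 is therefore both the oxocarbenium substituent at C2 and a strong internal π-nucleophile, and C4a and C8 are equivalent by symmetry.
4. Helpers: the pivalate (leaving group, lost in the key step), the ethoxy group on C4 (carries the ketone oxidation level, hydrolysed in the same operation) and the benzyl ethers (removed at the end).
5. Stereochemistry: the single stereocentre C2 (S) is set in the key step by a chiral counter-anion; every later condition is neutral or acidic, so the base-labile flavanone is not racemised.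

Key step: step 6

Remark: kaempferol, 4-fluorobenzaldehyde, 3,5-bis(benzyloxy)phenol and ethoxyethyne (solution in hexanes) are taken as commercial; the enantiomer of the acid that leads to the drawn configuration in step 6 is assigned by a test reaction.

**Route**

Step 1
Reactants: 1 kaempferol
Product: 2 kaempferol 3,5,7,4'-tetraacetate
Conditions: Ac2O (8 equiv), pyridine, 4-(dimethylamino)pyridine (cat.), rt to 50 °C
Reagents that add atoms: acetic anhydride, CC(=O)OC(C)=O
Why: Exhaustive O-acylation under nucleophilic catalysis should esterify all four hydroxyl groups, the hydrogen-bonded 5-OH included, and so differentiate them for the next step.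

Step 2
Reactants: 2 kaempferol 3,5,7,4'-tetraacetate
Product: 3 3,5-di-O-acetyl-7,4'-di-O-benzylkaempferol
Conditions: BnBr (2.5 equiv), K2CO3 (3 equiv), acetone, reflux
Reagents that add atoms: benzyl bromide, BrCc1ccccc1
Why: In this acetyl-to-benzyl exchange carbonate should cleave only the 7- and 4'-acetates, whose phenoxides are the best leaving groups because they are conjugated with the pyrone carbonyl (through ring A and vinylogously through C2=C3), and the phenoxides are benzylated as they form (Williamson ether synthesis), while the enol acetate at C3 and the peri acetate at C5 stay.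

Step 3
Reactants: 3 3,5-di-O-acetyl-7,4'-di-O-benzylkaempferol
Product: 4 7,4'-di-O-benzylkaempferol
Conditions: K2CO3 (0.3 equiv), MeOH/THF, 0 °C to rt, under N2
Reagents that add atoms: none
Why: Base-catalysed transesterification with methanol removes the two remaining acetates as methyl acetate and leaves the benzyl ethers, air being excluded because the 3-hydroxyflavone anion is oxidised by O2.

Step 4
Reactants: 4 7,4'-di-O-benzylkaempferol; 5 4-fluorobenzaldehyde
Product: 6 4-({7-(benzyloxy)-2-[4-(benzyloxy)phenyl]-5-hydroxy-4-oxo-4H-chromen-3-yl}oxy)benzaldehyde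
Conditions: K2CO3 (1.5 equiv), DMF, 90 °C, under N2, dark
Reagents that add atoms: none
Why: Nucleophilic aromatic substitution (addition–elimination) of the 3-olate on the fluoroarene activated by the para formyl group should give the aryl ether, the 3-OH being the more acidic and more nucleophilic of the two free hydroxyls because the 5-OH is locked in a hydrogen bond to the C4 carbonyl.

Step 5
Reactants: 6 4-({7-(benzyloxy)-2-[4-(benzyloxy)phenyl]-5-hydroxy-4-oxo-4H-chromen-3-yl}oxy)benzaldehyde; 7 3,5-bis(benzyloxy)phenol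
Product: 9 racemic [3,5-bis(benzyloxy)phenoxy][4-({7-(benzyloxy)-2-[4-(benzyloxy)phenyl]-5-hydroxy-4-oxo-4H-chromen-3-yl}oxy)phenyl]methyl pivalate, via α-chlorobenzyl pivalate 8 (not isolated)
Conditions: PivCl (1.3 equiv), ZnCl2 (5 mol%), CH2Cl2, 0 °C to rt, volatiles removed; then 7 (1.1 equiv), Cs2CO3 (1.3 equiv), MeCN, −20 to 0 °C
Reagents that add atoms: pivaloyl chloride, CC(C)(C)C(Cl)=O
Why: The acyl chloride adds across the aldehyde C=O under ZnCl2 catalysis to give the α-chloroalkyl ester, and the phenoxide of 7 then displaces the benzylic chloride on oxygen (O-alkylation as in the making of acyloxyalkyl aryl ethers; the hindered pivalate resists acyl transfer), the acetal centre being formed racemic, which is of no account because it becomes planar in step 6.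

Step 6
Reactants: 9 racemic [3,5-bis(benzyloxy)phenoxy][4-({7-(benzyloxy)-2-[4-(benzyloxy)phenyl]-5-hydroxy-4-oxo-4H-chromen-3-yl}oxy)phenyl]methyl pivalate; 10 ethoxyethyne
Product: 12 (2S)-5,7-bis(benzyloxy)-2-[4-({7-(benzyloxy)-2-[4-(benzyloxy)phenyl]-5-hydroxy-4-oxo-4H-chromen-3-yl}oxy)phenyl]chroman-4-one, via (2S)-4-ethoxy-2H-chromene 11 (not isolated)
Conditions: 10 (3 equiv), imidodiphosphorimidate acid HN[P(=NSO2CF3)(O2R*)]2 (5 mol%, added last, using the enantiomer that gives (2S)-11; R*O2 = 3,3'-bis[3,5-bis(trifluoromethyl)phenyl]-1,1'-binaphthalene-2,2'-diolate), CH2Cl2/toluene, −78 °C; then 1 M aq. HCl, THF, 0 °C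
Reagents that add atoms: water, O
Why: Proposed new method: the confined chiral acid protonates the most basic site of 9, the ester carbonyl, and pivalic acid leaves (departure of the phenol instead would give a much poorer, acyloxy-substituted cation), so the O-aryl oxocarbenium ion is formed as a contact ion pair with the chiral anion; the CH terminus of ethoxyethyne adds to it at the future C2, the ketenium ion that results (future C4) is taken at once by the ring carbon ortho to the ether oxygen, loss of the arene proton returns the acid, and aqueous acid then hydrolyses enol ether 11 to ketone 12. The closest known reaction type is the Lewis-acid-promoted formal [4+2] cycloaddition of aryl oxocarbenium ions with alkenes and alkynes (oxa-Povarov reaction, racemic), and the control element is borrowed from chiral-counteranion catalysis of additions to oxocarbenium ions and from the Brønsted-acid-catalysed enantioselective Povarov reaction of N-aryl iminium ions. Ring C closes by intramolecular Friedel–Crafts attack of C4a on the sp-hybridised ketenium carbon, a six-membered closure that is exo with respect to the C=O(+) bond attacked and leaves the C3=C4 double bond inside the ring. The only new stereocentre, C2, is set in the first C–C bond formation, in which the chiral anion is expected to shield the Re face of the planar cation so that the alkyne enters from the Si face (2S); the ring closure and the hydrolysis do not touch it. The step needs ionisation in the right direction (secured by the acyloxy leaving group), attack through the unsubstituted alkyne carbon (secured by the ethoxy group, which also stabilises the cation at C4 and carries the ketone oxidation level), ring closure faster than capture of the ketenium ion from outside (secured by ring A, whose C4a is activated by three oxygens) and no choice between the two ortho carbons (they are equivalent by the symmetry of the 3,5-bis(benzyloxy)phenoxy group).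

Step 7
Reactants: 12 (2S)-5,7-bis(benzyloxy)-2-[4-({7-(benzyloxy)-2-[4-(benzyloxy)phenyl]-5-hydroxy-4-oxo-4H-chromen-3-yl}oxy)phenyl]chroman-4-one
Product: 13 (2S)-2-(4-{[5,7-dihydroxy-2-(4-hydroxyphenyl)-4-oxo-4H-chromen-3-yl]oxy}phenyl)-5,7-dihydroxychroman-4-one (target)
Conditions: H2 (1 atm), 10% Pd/C, THF/MeOH, rt
Reagents that add atoms: none
Why: Hydrogenolysis of the four benzyl aryl ethers on Pd/C under neutral conditions should leave the hydrogen-bonded aryl ketone, the tetrasubstituted C2=C3 bond of the flavonol, the aryl ether and the base-sensitive C2 stereocentre untouched.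

**Compound list**

1 | kaempferol, 3,5,7-trihydroxy-2-(4-hydroxyphenyl)-4H-chromen-4-one | O=c1c(O)c(-c2ccc(O)cc2)oc2cc(O)cc(O)c12 | starting material
2 | kaempferol 3,5,7,4'-tetraacetate | CC(=O)Oc1ccc(cc1)-c1oc2cc(OC(C)=O)cc(OC(C)=O)c2c(=O)c1OC(C)=O | intermediate
3 | 3,5-di-O-acetyl-7,4'-di-O-benzylkaempferol | CC(=O)Oc1c(-c2ccc(OCc3ccccc3)cc2)oc2cc(OCc3ccccc3)cc(OC(C)=O)c2c1=O | intermediate
4 | 7,4'-di-O-benzylkaempferol, 7-(benzyloxy)-2-[4-(benzyloxy)phenyl]-3,5-dihydroxy-4H-chromen-4-one | O=c1c(O)c(-c2ccc(OCc3ccccc3)cc2)oc2cc(OCc3ccccc3)cc(O)c12 | intermediate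
5 | 4-fluorobenzaldehyde | O=Cc1ccc(F)cc1 | starting material
6 | 4-({7-(benzyloxy)-2-[4-(benzyloxy)phenyl]-5-hydroxy-4-oxo-4H-chromen-3-yl}oxy)benzaldehyde | O=Cc1ccc(Oc2c(-c3ccc(OCc4ccccc4)cc3)oc3cc(OCc4ccccc4)cc(O)c3c2=O)cc1 | intermediate
7 | 3,5-bis(benzyloxy)phenol | Oc1cc(OCc2ccccc2)cc(OCc2ccccc2)c1 | starting material
8 | racemic chloro[4-({7-(benzyloxy)-2-[4-(benzyloxy)phenyl]-5-hydroxy-4-oxo-4H-chromen-3-yl}oxy)phenyl]methyl pivalate | CC(C)(C)C(=O)OC(Cl)c1ccc(Oc2c(-c3ccc(OCc4ccccc4)cc3)oc3cc(OCc4ccccc4)cc(O)c3c2=O)cc1 | intermediate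
9 | racemic [3,5-bis(benzyloxy)phenoxy][4-({7-(benzyloxy)-2-[4-(benzyloxy)phenyl]-5-hydroxy-4-oxo-4H-chromen-3-yl}oxy)phenyl]methyl pivalate | CC(C)(C)C(=O)OC(Oc1cc(OCc2ccccc2)cc(OCc2ccccc2)c1)c1ccc(Oc2c(-c3ccc(OCc4ccccc4)cc3)oc3cc(OCc4ccccc4)cc(O)c3c2=O)cc1 | intermediate
10 | ethoxyethyne | C#COCC | starting material
11 | 7-(benzyloxy)-2-[4-(benzyloxy)phenyl]-3-{4-[(2S)-5,7-bis(benzyloxy)-4-ethoxy-2H-chromen-2-yl]phenoxy}-5-hydroxy-4H-chromen-4-one | CCOC1=C[C@@H](c2ccc(Oc3c(-c4ccc(OCc5ccccc5)cc4)oc4cc(OCc5ccccc5)cc(O)c4c3=O)cc2)Oc2cc(OCc3ccccc3)cc(OCc3ccccc3)c21 | intermediate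
12 | (2S)-5,7-bis(benzyloxy)-2-[4-({7-(benzyloxy)-2-[4-(benzyloxy)phenyl]-5-hydroxy-4-oxo-4H-chromen-3-yl}oxy)phenyl]chroman-4-one | O=C1C[C@@H](c2ccc(Oc3c(-c4ccc(OCc5ccccc5)cc4)oc4cc(OCc5ccccc5)cc(O)c4c3=O)cc2)Oc2cc(OCc3ccccc3)cc(OCc3ccccc3)c21 | intermediate
13 | (2S)-2-(4-{[5,7-dihydroxy-2-(4-hydroxyphenyl)-4-oxo-4H-chromen-3-yl]oxy}phenyl)-5,7-dihydroxychroman-4-one | O=C1C[C@@H](c2ccc(Oc3c(-c4ccc(O)cc4)oc4cc(O)cc(O)c4c3=O)cc2)Oc2cc(O)cc(O)c21 | target

**Count and risks**

Total step count: 7. Longest linear sequence: 7 steps (1 to 13); compounds 5, 7 and 10 enter as commercial materials.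

Step 6 (bears the label). It may fail through loss of enantiocontrol in a loose ion pair, binding of the acid to the pyrone carbonyl of the flavonol, cationic oligomerisation of the ynol ether by the strong acid, capture of the cation by another electron-rich ring or by the product enol ether, or capture of the ketenium ion by the ether oxygen with ring opening. The fallback uses known chemistry and forms the C2–aryl bond instead; it sets out from 4 and comes back at 12. Chan–Lam coupling of 4 with (4-bromophenyl)boronic acid (Cu(OAc)2, pyridine, 4 Å molecular sieves, CH2Cl2, air) should give 7-(benzyloxy)-2-[4-(benzyloxy)phenyl]-3-(4-bromophenoxy)-5-hydroxy-4H-chromen-4-one F1. Miyaura borylation (bis(pinacolato)diboron, PdCl2(dppf) with dppf = 1,1'-bis(diphenylphosphino)ferrocene, KOAc, 1,4-dioxane, 80 °C) should give 7-(benzyloxy)-2-[4-(benzyloxy)phenyl]-5-hydroxy-3-[4-(4,4,5,5-tetramethyl-1,3,2-dioxaborolan-2-yl)phenoxy]-4H-chromen-4-one F2. Benzylation of commercial 5,7-dihydroxy-4H-chromen-4-one (BnBr, K2CO3, DMF, 60 °C) gives 5,7-bis(benzyloxy)-4H-chromen-4-one F3. Rhodium-catalysed asymmetric 1,4-addition of F2 to F3 ([RhCl(C2H4)2]2, (1S,4S)-2,5-diphenylbicyclo[2.2.2]octa-2,5-diene or its antipode, KOH (0.2 equiv), 1,4-dioxane/water, 40 °C) should then give 12, with C2 set by the diene ligand.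

Step 5. It may fail through C-alkylation of the ambident phenoxide, acyl transfer from the chloro ester to the phenoxide, or ionisation of the acylal during isolation. The fallback sets out from 6 and comes back at 12; it replaces steps 5 and 6 by a Knoevenagel condensation and a catalytic asymmetric oxa-Michael ring closure. Commercial 1-[2,4-bis(benzyloxy)-6-hydroxyphenyl]ethanone is C-acylated as its dianion (LiN(SiMe3)2, then di-tert-butyl dicarbonate, THF, −78 °C) to tert-butyl 3-[2,4-bis(benzyloxy)-6-hydroxyphenyl]-3-oxopropanoate F4. Knoevenagel condensation of F4 with 6 (piperidine, AcOH, toluene, 4 Å molecular sieves) should give tert-butyl 2-[2,4-bis(benzyloxy)-6-hydroxybenzoyl]-3-[4-({7-(benzyloxy)-2-[4-(benzyloxy)phenyl]-5-hydroxy-4-oxo-4H-chromen-3-yl}oxy)phenyl]prop-2-enoate F5. A bifunctional cinchona thiourea, the N-[3,5-bis(trifluoromethyl)phenyl]thiourea of 9-amino-9-deoxy-epi-quinine or 9-amino-9-deoxy-epi-quinidine (whichever has the required handedness; toluene, −25 °C), should close ring C by enantioselective intramolecular oxa-Michael addition to tert-butyl (2S)-5,7-bis(benzyloxy)-2-[4-({7-(benzyloxy)-2-[4-(benzyloxy)phenyl]-5-hydroxy-4-oxo-4H-chromen-3-yl}oxy)phenyl]-4-oxochromane-3-carboxylate F6. p-Toluenesulfonic acid in toluene at 80 °C then removes the ester group by loss of 2-methylpropene and CO2 and gives 12.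

Step 4. It may fail because oxidative ring cleavage of the 3-olate at 90 °C, or its addition to the aldehyde, outruns the substitution. The fallback sets out from 4 and comes back at 6: Chan–Lam coupling with (4-formylphenyl)boronic acid (Cu(OAc)2, pyridine, 4 Å molecular sieves, CH2Cl2, air, rt), an oxidative copper-mediated O-arylation that needs neither an activated fluoroarene nor heating. It makes no compound outside the list (entry F0).

**Further compounds**

F1 | step 6 | 7-(benzyloxy)-2-[4-(benzyloxy)phenyl]-3-(4-bromophenoxy)-5-hydroxy-4H-chromen-4-one | Brc1ccc(Oc2c(-c3ccc(OCc4ccccc4)cc3)oc3cc(OCc4ccccc4)cc(O)c3c2=O)cc1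
F2 | step 6 | 7-(benzyloxy)-2-[4-(benzyloxy)phenyl]-5-hydroxy-3-[4-(4,4,5,5-tetramethyl-1,3,2-dioxaborolan-2-yl)phenoxy]-4H-chromen-4-one | CC1(C)OB(OC1(C)C)c1ccc(Oc2c(-c3ccc(OCc4ccccc4)cc3)oc3cc(OCc4ccccc4)cc(O)c3c2=O)cc1
F3 | step 6 | 5,7-bis(benzyloxy)-4H-chromen-4-one | O=c1ccoc2cc(OCc3ccccc3)cc(OCc3ccccc3)c12
F4 | step 5 | tert-butyl 3-[2,4-bis(benzyloxy)-6-hydroxyphenyl]-3-oxopropanoate | CC(C)(C)OC(=O)CC(=O)c1c(O)cc(OCc2ccccc2)cc1OCc1ccccc1
F5 | step 5 | tert-butyl 2-[2,4-bis(benzyloxy)-6-hydroxybenzoyl]-3-[4-({7-(benzyloxy)-2-[4-(benzyloxy)phenyl]-5-hydroxy-4-oxo-4H-chromen-3-yl}oxy)phenyl]prop-2-enoate | CC(C)(C)OC(=O)C(=Cc1ccc(Oc2c(-c3ccc(OCc4ccccc4)cc3)oc3cc(OCc4ccccc4)cc(O)c3c2=O)cc1)C(=O)c1c(O)cc(OCc2ccccc2)cc1OCc1ccccc1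
F6 | step 5 | tert-butyl (2S)-5,7-bis(benzyloxy)-2-[4-({7-(benzyloxy)-2-[4-(benzyloxy)phenyl]-5-hydroxy-4-oxo-4H-chromen-3-yl}oxy)phenyl]-4-oxochromane-3-carboxylate | O=C1C(C(=O)OC(C)(C)C)[C@@H](c2ccc(Oc3c(-c4ccc(OCc5ccccc5)cc4)oc4cc(OCc5ccccc5)cc(O)c4c3=O)cc2)Oc2cc(OCc3ccccc3)cc(OCc3ccccc3)c21
F0 | step 4 | none | none
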